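The intermediate, which the starting material gives in a first-order step, is shared among the first nucleophile (giving target), the second nucleophile, solvolysis and the starting material itself, so a flask's target is reckoned here as conversion times the share of consumed starting material that ends as target.

| flask | starting material | first nucleophile | second nucleophile | temperature | remark | time |
|---|---|---|---|---|---|---|
| ash | 5 mM | 30 mM | 30 mM | −15 °C | run made earlier |  |
| birch | 20 mM | 30 mM | 30 mM | 20 °C | run made earlier |  |
| larch | 10 mM | 30 mM | 60 mM | −15 °C | run made earlier |  |
| delta | 10 mM | 30.0 mM | 30.0 mM |  | at −10 °C until 4.0 h, from then on at 50 °C | 8.0 h |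
| alpha | 10 mM | 30.0 mM | 30.0 mM | 50 °C |  | 8.0 h |
| eta | 10 mM | 30.0 mM | 30.0 mM | 20 °C |  | 8.0 h |
| beta | 10 mM | 30.0 mM | 30.0 mM | −10 °C |  | 8.0 h |

| run | time / h | target / % | starting material / % |
|---|---|---|---|
| ash | 12.0 | 0.6 | 97.9 |
| ash | 30.0 | 1.3 | 94.6 |
| ash | 60.0 | 5.9 | 88.4 |
| ash | 96.0 | 7.9 | 85.6 |
| ash | 144 | 11.9 | 77.6 |
| ash | 192 | 15.6 | 70.1 |
| ash | 240 | 18.7 | 65.7 |
| birch | 2.00 | 8.7 | 60.5 |
| birch | 6.00 | 22.1 | 24.7 |
| birch | 12.0 | 26.3 | 8.5 |
| birch | 20.0 | 31.1 | 2.5 |
| birch | 25.0 | 29.1 | 0 |
| birch | 40.0 | 30.6 | 0 |
| larch | 50.0 | 3.7 | 92.1 |
| larch | 96.0 | 6.0 | 83.6 |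
| larch | 144 | 9.0 | 76.1 |
| larch | 192 | 12.5 | 69.9 |
| larch | 240 | 14.4 | 65.8 |

(readings scatter by 1 percentage point)

- percentages count the starting material that a species holds: one side product counts as two
- the analysis behind the earlier runs scatters by 1 percentage point, standard deviation
- steps under discussion: starting material -> intermediate; first nucleophile + intermediate -> target; second nucleophile + intermediate -> other capture product; intermediate -> solvolysis product; target -> over-reaction product; starting material + intermediate -> side product

1. the best flask by amount of target, in percent of the starting material charged; "all alike" if 1.5 percentage points covers them all (delta / alpha / eta / beta / all alike)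
2. amount of target at the end, in percent of the starting material charged, delta
3. amount of target at the end, in percent of the starting material charged, alpha
4. amount of target at the end, in percent of the starting material charged, eta
5. amount of target at the end, in percent of the starting material charged, beta

Conversion comes two ways, as the logarithm of charged over remaining starting material divided by time. The ash run gives a rate constant k of 0.00175 /h, and the larch run, with twice the starting material and twice the second nucleophile, gives 0.00174 /h, about the same, so this first-order clock is trusted. The birch run gives 0.205 /h at 20 °C, which puts eta at a conversion of 80.7 %. Interpolated between ash and birch, k is 0.00346 /h at −10 °C, which puts beta at 2.73 %.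

The share is harder. Let the capture odds Θ, a selectivity factor, be target over everything else the consumed starting material has become, at the last reading. Ash gives 1.20 and larch gives 0.727, lower at the same temperature, so here the two ways part. Larch is set aside: its second nucleophile stands at 60 mM against 30 mM of first, whereas ash, like the asked flasks, holds the two equal. Birch gives 0.441, so the fall factor F, the ratio of Θ at −15 °C to Θ at 20 °C, is 2.72; the step in charge from 5 mM to 20 mM rides along in this reading.

Carried on in proportion to temperature, F leaves a share of 15.8 % at 50 °C. My reckoning therefore gives that much target for alpha, and about that for delta, whose cold stage converts 1.37 %. It gives 1.39 % for beta and 24.7 % for eta, the highest.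

The forecast also chose eta, but with delta 25 %, alpha 24 %, eta 29.5 % and beta 1.4 %, holding for the hot flask that “selectivity is near 0.27”; its alpha stands above mine.

    starting material → intermediate (k = 5.30 × 10⁻⁵ /s, Ea = 86.0 kJ/mol)
    first nucleophile + intermediate → target (k = 0.0190 /M/s, Ea = 44.0 kJ/mol)
    second nucleophile + intermediate → other capture product (k = 0.0170 /M/s, Ea = 58.0 kJ/mol)
    intermediate → solvolysis product (k = 3.30 × 10⁻⁴ /s, Ea = 80.0 kJ/mol)
    target → over-reaction product (k = 1.30 × 10⁻⁷ /s, Ea = 109 kJ/mol)
    starting material + intermediate → side product (k = 0.0260 /M/s, Ea = 48.0 kJ/mol)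
    (constants at 20 °C)

The flasks give eta as best, with delta 16.9 %, alpha 14.9 %, eta 26.3 % and beta 1.05 %. Alpha also holds 3.87 % of over-reaction product at 8.00 h, so 18.7 % of the charge passed through target, more than the 15.8 % that F gave. Delta, at 8.00 h, holds 16.9 % of target and 2.02 % of over-reaction product, 19.0 % together against the same 15.8 % from F.

Readings and results are calculated for substances that don't exist; noise was put on by code.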